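**Retrosynthetic overview** (drimane numbering: C1 carries the ester, C4 the gem-dimethyl group, C5/C10 are the ring-fusion carbons, C9 carries C11, C8 carries C12)

1. Target 24 ⇐ aryl silyl ether cleavage, Swern oxidation of the 11,12-diol and C1 esterification ⇐ triol 16 ⇐ LiAlH4 reduction of the tricyclic keto lactone 15.
2. 15 ⇐ key step from the monocyclic dihydrofuran enal 13: a conjugate addition makes C5–C10 (ring A), then an olefination makes C7=C8 (ring B); the lactone closes last and is opened again in the next step.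
3. Enabling feature: O1 and O11 are 1,4-related across C1–C10–C9–C11, so the C1 carbonyl can be held as a cyclic enol ether (2,3-dihydrofuran O–C11–C9–C10=C1). This makes C10 nucleophilic with fixed geometry and lets C9 bias its faces. C5 and C7 are the β- and carbonyl carbons of an enal that the C4 gem-dimethyl group keeps free of γ-hydrogens, and the C12 carbonyl (with a phosphonate) acidifies C8.
4. 13 ⇐ cross metathesis (enal), thioester–alkylborane coupling (C1–C2) and a catalytic asymmetric Mukaiyama–Michael addition (C9–C10) that sets C9; C10 and C5 (key step) and C1 (hydride reduction) are relayed from C9, with the amine catalyst reinforcing C5.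
5. Ring order: dihydrofuran (temporary) → ring A → ring B → lactone (temporary).

Key step: step 7

Remark: C8 and C10 in 6, 9, 10, 11 and 13 (and C8 in 14, C1 in 10) are epimer mixtures and are left undefined in the SMILES, because C10 is erased in step 5 and C8 in step 7; hydroxy ketone 14 is drawn in its open form, which equilibrates with the cyclic hemiketal.

**Step 1**
Reactants: 1 S-ethyl propanethioate
Product: 2 (Z)-1-(ethylsulfanyl)-1-(trimethylsilyloxy)prop-1-ene
Conditions: LiN(iPr)2, THF, −78 °C; Me3SiCl, −78 → 0 °C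
Reagents that add atoms: chlorotrimethylsilane C[Si](C)(C)Cl
Why: Kinetic enolisation of the thioester and O-silylation (silyl ketene acetal formation) should give the nucleophile for step 3, whose geometry only affects C10, a centre that is erased later.

**Step 2**
Reactants: 3 (tert-butyldimethylsilyloxy)acetaldehyde, 4 trimethyl phosphonoacetate
Product: 5 methyl 4-(tert-butyldimethylsilyloxy)-2-(dimethoxyphosphoryl)but-2-enoate (E/Z mixture)
Conditions: TiCl4, N-methylmorpholine, THF, 0 → 23 °C
Reagents that add atoms: none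
Why: Knoevenagel condensation of an aliphatic aldehyde with a phosphonoacetate under TiCl4/amine activation should give the doubly activated alkene, with no stereocenter formed.

**Step 3**
Reactants: 5 methyl 4-(tert-butyldimethylsilyloxy)-2-(dimethoxyphosphoryl)but-2-enoate, 2 (Z)-1-(ethylsulfanyl)-1-(trimethylsilyloxy)prop-1-ene
Product: 6 S-ethyl (3S)-3-[(tert-butyldimethylsilyloxy)methyl]-4-(dimethoxyphosphoryl)-5-methoxy-2-methyl-5-oxopentanethioate
Conditions: [Cu((S,S)-tBu-box)](SbF6)2 (10 mol %; tBu-box = 2,2′-isopropylidenebis(4-tert-butyl-2-oxazoline)), (CF3)2CHOH (2 equiv), toluene–CH2Cl2, −78 → −40 °C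
Reagents that add atoms: none
Why: Proposed new method: the ester and phosphoryl oxygens of 5 should chelate divalent copper in a six-membered ring as alkylidene malonates do, so that the C2-symmetric bis(oxazoline) ligand screens one face of C9 (both alkene isomers should converge because the chelate is nearly C2-symmetric) and the silyl ketene acetal adds to the open face to set C9 (3S in 6), with hexafluoroisopropanol taking up the silyl group; the closest known reaction is the copper–bis(oxazoline)-catalysed Mukaiyama–Michael addition of thioester silyl ketene acetals to alkylidene malonates.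

**Step 4**
Reactants: 7 3,3-dimethylpenta-1,4-diene, 6 S-ethyl (3S)-3-[(tert-butyldimethylsilyloxy)methyl]-4-(dimethoxyphosphoryl)-5-methoxy-2-methyl-5-oxopentanethioate
Product: 9 methyl (3S)-3-[(tert-butyldimethylsilyloxy)methyl]-2-(dimethoxyphosphoryl)-4,8,8-trimethyl-5-oxodec-9-enoate, via alkylborane 8 (not isolated)
Conditions: 7 (3 equiv), 9-BBN, THF, 0 → 23 °C, excess 7 removed in vacuo; then 6, Pd(PPh3)4 (5 mol %), Cu(O2C-C4H3S) (copper thiophene-2-carboxylate, 1.5 equiv), Cs2CO3, THF, 45 °C
Reagents that add atoms: none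
Why: Anti-Markovnikov hydroboration of one vinyl group followed by Liebeskind–Srogl coupling of the thiol ester with the B-alkyl borane (zerovalent palladium, copper carboxylate as thiophile) should give the ketone without touching the methyl ester, phosphonate or silyl ether, and forms no stereocenter.

**Step 5**
Reactants: 9 methyl (3S)-3-[(tert-butyldimethylsilyloxy)methyl]-2-(dimethoxyphosphoryl)-4,8,8-trimethyl-5-oxodec-9-enoate
Product: 11 methyl 2-(dimethoxyphosphoryl)-2-[(3S)-5-(3,3-dimethylpent-4-en-1-yl)-4-methyl-2,3-dihydrofuran-3-yl]acetate, via cyclic methyl ketal 10 (not isolated)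
Conditions: CSA (10 mol %), MeOH, 23 °C; evaporate; PPTS (5 mol %), toluene, 110 °C, MeOH distilled off
Reagents that add atoms: none
Why: Acid methanolysis of the primary silyl ether frees the C11 hydroxyl, which traps the C1 ketone as the five-membered cyclic methyl ketal (methanol as solvent keeps C12 as its methyl ester), and acid-catalysed loss of methanol under thermodynamic control should give the more substituted endocyclic enol ether, so that C10 becomes trigonal while C9 is untouched.

**Step 6**
Reactants: 11 methyl 2-(dimethoxyphosphoryl)-2-[(3S)-5-(3,3-dimethylpent-4-en-1-yl)-4-methyl-2,3-dihydrofuran-3-yl]acetate, 12 (E)-but-2-enal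
Product: 13 methyl 2-(dimethoxyphosphoryl)-2-[(3S)-5-[(E)-3,3-dimethyl-6-oxohex-4-en-1-yl]-4-methyl-2,3-dihydrofuran-3-yl]acetate
Conditions: second-generation Hoveyda–Grubbs catalyst RuCl2(H2IMes)(=CH-C6H4-2-OiPr) (5 mol %), 12 (5 equiv), CH2Cl2, 40 °C
Reagents that add atoms: none
Why: Olefin cross metathesis of the monosubstituted vinyl group with crotonaldehyde should give the (E)-enal under thermodynamic control, the tetrasubstituted enol ether being too hindered to engage the ruthenium alkylidene.

**Step 7**
Reactants: 13 methyl 2-(dimethoxyphosphoryl)-2-[(3S)-5-[(E)-3,3-dimethyl-6-oxohex-4-en-1-yl]-4-methyl-2,3-dihydrofuran-3-yl]acetate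
Product: 15 (5S,9R,10S)-1-oxodrim-7-en-12,11-olide, via keto aldehyde 14 (not isolated)
Conditions: (S)-2-[diphenyl(trimethylsilyloxy)methyl]pyrrolidine (20 mol %), 4-nitrobenzoic acid (20 mol %), H2O (2 equiv), toluene, 0 → 23 °C; then MeCN, LiCl, DBU, 23 → 45 °C; aqueous NH4Cl work-up
Reagents that add atoms: water O
Why: Proposed new method: the amine condenses with the enal to an (E)-iminium ion, C10 of the cyclic enol ether adds to C5, water captures the C1 oxocarbenium ion and hydrolyses the enamine to give 14, and after LiCl/DBU is added the C8 phosphonate carbanion olefinates the C7 aldehyde (Horner–Wadsworth–Emmons reaction), after which O11 lactonises onto C12. The closest known reactions are the amine-catalysed Mukaiyama–Michael addition of silyl enol ethers and 2-silyloxyfurans to enals, here extended to an alkyl enol ether in an intramolecular setting, and one-pot Michael/Horner–Wadsworth–Emmons annulations to cyclohexenecarboxylates. Ring A closes in a 6-(enolendo)-exo-trig mode (enol ether carbon onto the iminium β-carbon) and ring B in a 6-(enolexo)-exo-trig mode (C8 carbanion onto the C7 carbonyl, then loss of dimethyl phosphate). C10 is controlled by the C9 stereocenter of the dihydrofuran, C5 bonding anti to the C8 side chain, while the ring fixes the enol ether geometry (C2 cis to the methyl group) so that the methyl group ends up axial; C5 is controlled by the catalyst, whose diphenyl(silyloxy)methyl arm screens one face of the iminium ion so that C10 adds to the Si face of C5 in an open antiperiplanar arrangement that leaves C6 equatorial and H5 anti to the C10 methyl group (trans ring fusion). The step needs site selectivity (C10 and not C8 as first nucleophile, 1,4- and not 1,2-addition) and the open rather than the hetero-Diels–Alder mode of addition: the first is secured by ring size (C8 could reach C5 or C7 only through eight- and ten-membered rings), by the C4 gem-dimethyl group that leaves the enal without γ-hydrogens and by adding the base only after the enal is consumed, the second by the amine, which replaces the carbonyl oxygen that a cycloaddition would need.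

**Step 8**
Reactants: 15 (5S,9R,10S)-1-oxodrim-7-en-12,11-olide
Product: 16 (1R,5S,9S,10S)-drim-7-ene-1,11,12-triol
Conditions: LiAlH4, THF, −20 → 0 °C; H2O, aqueous NaOH
Reagents that add atoms: none
Why: Hydride reduction opens the lactone to the 11,12-diol and reduces the C1 ketone by axial attack from the α face (the β face is screened by the axial C10 methyl group and the C11 oxygen), which should set the equatorial 1β-hydroxyl (1R).

**Step 9**
Reactants: 16 (1R,5S,9S,10S)-drim-7-ene-1,11,12-triol
Product: 17 (1R,5S,9S,10S)-11,12-bis(tert-butyldimethylsilyloxy)drim-7-en-1-ol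
Conditions: TBSCl (2.2 equiv), imidazole, CH2Cl2, 0 °C
Reagents that add atoms: tert-butyldimethylsilyl chloride CC(C)(C)[Si](C)(C)Cl
Why: Silylation should be much faster at the two primary hydroxyls than at the secondary C1 hydroxyl next to the quaternary C10, so that only the acylation site stays free.

**Step 10**
Reactants: 18 (E)-3-(4-hydroxyphenyl)prop-2-enoic acid
Product: 20 (E)-3-[4-(tert-butyldimethylsilyloxy)phenyl]prop-2-enoic acid, via silyl ester 19 (not isolated)
Conditions: TBSCl (2.3 equiv), imidazole, DMF, 23 °C; then K2CO3 (10 mol %), MeOH, 0 °C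
Reagents that add atoms: tert-butyldimethylsilyl chloride CC(C)(C)[Si](C)(C)Cl
Why: Exhaustive silylation followed by selective methanolysis of the far more labile silyl ester should leave the phenol protected and the acid free.

**Step 11**
Reactants: 17 (1R,5S,9S,10S)-11,12-bis(tert-butyldimethylsilyloxy)drim-7-en-1-ol, 20 (E)-3-[4-(tert-butyldimethylsilyloxy)phenyl]prop-2-enoic acid
Product: 21 (1R,5S,9S,10S)-11,12-bis(tert-butyldimethylsilyloxy)drim-7-en-1-yl (E)-3-[4-(tert-butyldimethylsilyloxy)phenyl]prop-2-enoate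
Conditions: DCC, DMAP (1 equiv), CH2Cl2, 23 → 40 °C
Reagents that add atoms: none
Why: Steglich esterification through the acylpyridinium ion should acylate the hindered equatorial C1 hydroxyl with retention at C1 and without touching the (E)-alkene.

**Step 12**
Reactants: 21 (1R,5S,9S,10S)-11,12-bis(tert-butyldimethylsilyloxy)drim-7-en-1-yl (E)-3-[4-(tert-butyldimethylsilyloxy)phenyl]prop-2-enoate
Product: 22 (1R,5S,9S,10S)-11,12-dihydroxydrim-7-en-1-yl (E)-3-[4-(tert-butyldimethylsilyloxy)phenyl]prop-2-enoate
Conditions: CSA (20 mol %), MeOH–CH2Cl2, 0 °C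
Reagents that add atoms: none
Why: Acid-catalysed methanolysis should cleave the two primary alkyl silyl ethers much faster than the aryl silyl ether, and the cold acidic medium should suppress acyl migration from O1 to O11.

**Step 13**
Reactants: 22 (1R,5S,9S,10S)-11,12-dihydroxydrim-7-en-1-yl (E)-3-[4-(tert-butyldimethylsilyloxy)phenyl]prop-2-enoate
Product: 23 (1R,5S,9R,10S)-11,12-dioxodrim-7-en-1-yl (E)-3-[4-(tert-butyldimethylsilyloxy)phenyl]prop-2-enoate
Conditions: (COCl)2, DMSO, CH2Cl2, −78 °C; Et3N, −78 → −30 °C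
Reagents that add atoms: none
Why: Swern oxidation activates both hydroxyls as alkoxysulfonium ions before base is added, so the 1,4-dialdehyde should form without lactol or lactone formation and, in the cold, without epimerisation at C9.

**Step 14**
Reactants: 23 (1R,5S,9R,10S)-11,12-dioxodrim-7-en-1-yl (E)-3-[4-(tert-butyldimethylsilyloxy)phenyl]prop-2-enoate
Product: 24 (1R,5S,9R,10S)-11,12-dioxodrim-7-en-1-yl (E)-3-(4-hydroxyphenyl)prop-2-enoate
Conditions: Bu4NF, AcOH, THF, 0 °C
Reagents that add atoms: none
Why: Fluoride should cleave the aryl silyl ether within minutes, and the acetic acid buffer should keep the medium too weakly basic to epimerise C9 or cleave the cinnamate.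

**Compound list**

1 | S-ethyl propanethioate | CCC(=O)SCC | starting material
2 | (Z)-1-(ethylsulfanyl)-1-(trimethylsilyloxy)prop-1-ene | C/C=C(/O[Si](C)(C)C)SCC | intermediate
3 | (tert-butyldimethylsilyloxy)acetaldehyde | O=CCO[Si](C)(C)C(C)(C)C | starting material
4 | trimethyl phosphonoacetate | COC(=O)CP(=O)(OC)OC | starting material
5 | methyl 4-(tert-butyldimethylsilyloxy)-2-(dimethoxyphosphoryl)but-2-enoate (E/Z mixture) | COC(=O)C(=CCO[Si](C)(C)C(C)(C)C)P(=O)(OC)OC | intermediate
6 | S-ethyl (3S)-3-[(tert-butyldimethylsilyloxy)methyl]-4-(dimethoxyphosphoryl)-5-methoxy-2-methyl-5-oxopentanethioate (epimers at C2 and C4 of the chain) | CCSC(=O)C(C)[C@@H](CO[Si](C)(C)C(C)(C)C)C(C(=O)OC)P(=O)(OC)OC | intermediate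
7 | 3,3-dimethylpenta-1,4-diene | C=CC(C)(C)C=C | starting material
8 | 9-(3,3-dimethylpent-4-en-1-yl)-9-borabicyclo[3.3.1]nonane (not isolated) | C=CC(C)(C)CCB1C2CCCC1CCC2 | intermediate
9 | methyl (3S)-3-[(tert-butyldimethylsilyloxy)methyl]-2-(dimethoxyphosphoryl)-4,8,8-trimethyl-5-oxodec-9-enoate | C=CC(C)(C)CCC(=O)C(C)[C@@H](CO[Si](C)(C)C(C)(C)C)C(C(=O)OC)P(=O)(OC)OC | intermediate
10 | methyl 2-(dimethoxyphosphoryl)-2-[(3S)-5-(3,3-dimethylpent-4-en-1-yl)-5-methoxy-4-methyloxolan-3-yl]acetate (not isolated) | C=CC(C)(C)CCC1(OC)OC[C@@H](C(C(=O)OC)P(=O)(OC)OC)C1C | intermediate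
11 | methyl 2-(dimethoxyphosphoryl)-2-[(3S)-5-(3,3-dimethylpent-4-en-1-yl)-4-methyl-2,3-dihydrofuran-3-yl]acetate | C=CC(C)(C)CCC1=C(C)[C@@H](CO1)C(C(=O)OC)P(=O)(OC)OC | intermediate
12 | (E)-but-2-enal (crotonaldehyde) | C/C=C/C=O | starting material
13 | methyl 2-(dimethoxyphosphoryl)-2-[(3S)-5-[(E)-3,3-dimethyl-6-oxohex-4-en-1-yl]-4-methyl-2,3-dihydrofuran-3-yl]acetate | O=C/C=C/C(C)(C)CCC1=C(C)[C@@H](CO1)C(C(=O)OC)P(=O)(OC)OC | intermediate
14 | methyl (3S)-2-(dimethoxyphosphoryl)-4-hydroxy-3-[(1S,2S)-1,3,3-trimethyl-6-oxo-2-(2-oxoethyl)cyclohexyl]butanoate (open form of the hemiketal; not isolated) | O=CC[C@H]1C(C)(C)CCC(=O)[C@]1(C)[C@@H](CO)C(C(=O)OC)P(=O)(OC)OC | intermediate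
15 | (5S,9R,10S)-1-oxodrim-7-en-12,11-olide (C1 ketone; C12 carbonyl lactonised to O11; 5α-H, 9α-H, 10β-CH3) | CC1(C)CCC(=O)[C@]2(C)[C@H]3COC(=O)C3=CC[C@@H]12 | intermediate
16 | (1R,5S,9S,10S)-drim-7-ene-1,11,12-triol (1β-OH) | CC1(C)CC[C@@H](O)[C@]2(C)[C@@H](CO)C(CO)=CC[C@@H]12 | intermediate
17 | (1R,5S,9S,10S)-11,12-bis(tert-butyldimethylsilyloxy)drim-7-en-1-ol | CC1(C)CC[C@@H](O)[C@]2(C)[C@@H](CO[Si](C)(C)C(C)(C)C)C(CO[Si](C)(C)C(C)(C)C)=CC[C@@H]12 | intermediate
18 | (E)-3-(4-hydroxyphenyl)prop-2-enoic acid (p-coumaric acid) | OC(=O)/C=C/c1ccc(O)cc1 | starting material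
19 | tert-butyldimethylsilyl (E)-3-[4-(tert-butyldimethylsilyloxy)phenyl]prop-2-enoate (not isolated) | CC(C)(C)[Si](C)(C)OC(=O)/C=C/c1ccc(O[Si](C)(C)C(C)(C)C)cc1 | intermediate
20 | (E)-3-[4-(tert-butyldimethylsilyloxy)phenyl]prop-2-enoic acid | OC(=O)/C=C/c1ccc(O[Si](C)(C)C(C)(C)C)cc1 | intermediate
21 | (1R,5S,9S,10S)-11,12-bis(tert-butyldimethylsilyloxy)drim-7-en-1-yl (E)-3-[4-(tert-butyldimethylsilyloxy)phenyl]prop-2-enoate | CC1(C)CC[C@@H](OC(=O)/C=C/c2ccc(O[Si](C)(C)C(C)(C)C)cc2)[C@]2(C)[C@@H](CO[Si](C)(C)C(C)(C)C)C(CO[Si](C)(C)C(C)(C)C)=CC[C@@H]12 | intermediate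
22 | (1R,5S,9S,10S)-11,12-dihydroxydrim-7-en-1-yl (E)-3-[4-(tert-butyldimethylsilyloxy)phenyl]prop-2-enoate | CC1(C)CC[C@@H](OC(=O)/C=C/c2ccc(O[Si](C)(C)C(C)(C)C)cc2)[C@]2(C)[C@@H](CO)C(CO)=CC[C@@H]12 | intermediate
23 | (1R,5S,9R,10S)-11,12-dioxodrim-7-en-1-yl (E)-3-[4-(tert-butyldimethylsilyloxy)phenyl]prop-2-enoate | CC1(C)CC[C@@H](OC(=O)/C=C/c2ccc(O[Si](C)(C)C(C)(C)C)cc2)[C@]2(C)[C@@H](C=O)C(C=O)=CC[C@@H]12 | intermediate
24 | (1R,5S,9R,10S)-11,12-dioxodrim-7-en-1-yl (E)-3-(4-hydroxyphenyl)prop-2-enoate (CNP0187624.1) | CC1(C)CC[C@@H](OC(=O)/C=C/c2ccc(O)cc2)[C@]2(C)[C@@H](C=O)C(C=O)=CC[C@@H]12 | target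

**Step count and risks**

Total step count: 14 (steps 1 and 10 are one-step branches). Longest linear sequence: 12 steps (steps 2–9 and 11–14).

Steps most likely to fail:

Step 7. The tetrasubstituted enol ether may add too slowly to the hindered iminium ion, so that hydration of the dihydrofuran or an acid-promoted hetero-Diels–Alder closure to the cis-fused ketal takes over. The fallback replaces the enol ether by enolate chemistry and sets out from ketone 9. Cross metathesis of 9 with 12 under the conditions of step 6 would give the keto enal F1. Cs2CO3 in MeCN would then bring about the known sequence of intramolecular Michael addition of the ketone enolate (C10 onto C5) and Horner–Wadsworth–Emmons ring closure to the bicyclic silyl ether keto ester F2. The C5/C10 diastereomers would have to be separated, since C10 is then under acyclic substrate control only. HF·pyridine followed by CSA (desilylation and lactonisation) would return the route to 15.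

Step 3. Chelation of the phosphonoacetate to divalent copper may be too weak, or the two alkene isomers of 5 may fail to converge, so that facial selectivity at C9 erodes. The fallback uses the established alkylidene malonate acceptor, brings in phosphorus later and sets out from 3. Knoevenagel condensation of 3 with dimethyl malonate would give the alkylidene malonate F3. The copper–bis(oxazoline)-catalysed Mukaiyama–Michael addition of 2 would give the malonate thioester F4. Coupling with 8 as in step 4 would give the keto malonate F5, and Krapcho dealkoxycarbonylation (LiCl, wet DMSO, 140 °C) the keto ester F6. The conditions of step 5 would give the cyclic methyl ketal F7 and then the dihydrofuran ester F8. C8 phosphorylation of the lithium ester enolate (LiN(iPr)2, 2.2 equiv, ClP(O)(OMe)2, THF, −78 → 0 °C, with O-to-C phosphoryl shift) would return the route to 11.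

Step 6. The ruthenium alkylidene may be intercepted by the electron-rich dihydrofuran or turn over too slowly at the neopentyl-type vinyl group. The fallback moves the metathesis to the hydrocarbon stage, makes the enal by allylic oxidation and sets out from 7 and 6. Cross metathesis of excess 7 with (Z)-1,4-bis(tert-butyldimethylsilyloxy)but-2-ene (second-generation Grubbs catalyst RuCl2(=CHPh)(H2IMes)(PCy3)) would give the dienyl silyl ether F9. Hydroboration with 9-BBN would give the borane F10, and coupling with 6 as in step 4 the ketone F11. The conditions of step 5 would give the ketal alcohol F12 and then the dihydrofuran allylic alcohol F13. MnO2 in CH2Cl2 would oxidise the allylic alcohol and return the route to 13.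

Further compounds
F1 | step 7 | methyl (3S,9E)-3-[(tert-butyldimethylsilyloxy)methyl]-2-(dimethoxyphosphoryl)-4,8,8-trimethyl-5,11-dioxoundec-9-enoate | O=C/C=C/C(C)(C)CCC(=O)C(C)[C@@H](CO[Si](C)(C)C(C)(C)C)C(C(=O)OC)P(=O)(OC)OC
F2 | step 7 | methyl (5S,9R,10S)-11-(tert-butyldimethylsilyloxy)-1-oxodrim-7-en-12-oate | CC1(C)CCC(=O)[C@]2(C)[C@@H](CO[Si](C)(C)C(C)(C)C)C(C(=O)OC)=CC[C@@H]12
F3 | step 3 | dimethyl 2-[2-(tert-butyldimethylsilyloxy)ethylidene]propanedioate | COC(=O)C(=CCO[Si](C)(C)C(C)(C)C)C(=O)OC
F4 | step 3 | dimethyl 2-[(2S)-1-(tert-butyldimethylsilyloxy)-4-(ethylsulfanyl)-3-methyl-4-oxobutan-2-yl]propanedioate | CCSC(=O)C(C)[C@@H](CO[Si](C)(C)C(C)(C)C)C(C(=O)OC)C(=O)OC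
F5 | step 3 | dimethyl 2-[(2R)-1-(tert-butyldimethylsilyloxy)-3,7,7-trimethyl-4-oxonon-8-en-2-yl]propanedioate | C=CC(C)(C)CCC(=O)C(C)[C@@H](CO[Si](C)(C)C(C)(C)C)C(C(=O)OC)C(=O)OC
F6 | step 3 | methyl (3S)-3-[(tert-butyldimethylsilyloxy)methyl]-4,8,8-trimethyl-5-oxodec-9-enoate | C=CC(C)(C)CCC(=O)C(C)[C@@H](CO[Si](C)(C)C(C)(C)C)CC(=O)OC
F7 | step 3 | methyl 2-[(3S)-5-(3,3-dimethylpent-4-en-1-yl)-5-methoxy-4-methyloxolan-3-yl]acetate | C=CC(C)(C)CCC1(OC)OC[C@@H](CC(=O)OC)C1C
F8 | step 3 | methyl 2-[(3S)-5-(3,3-dimethylpent-4-en-1-yl)-4-methyl-2,3-dihydrofuran-3-yl]acetate | C=CC(C)(C)CCC1=C(C)[C@@H](CO1)CC(=O)OC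
F9 | step 6 | (E)-tert-butyl[(4,4-dimethylhexa-2,5-dien-1-yl)oxy]dimethylsilane | C=CC(C)(C)/C=C/CO[Si](C)(C)C(C)(C)C
F10 | step 6 | 9-[(E)-6-(tert-butyldimethylsilyloxy)-3,3-dimethylhex-4-en-1-yl]-9-borabicyclo[3.3.1]nonane | CC(C)(C)[Si](C)(C)OC/C=C/C(C)(C)CCB1C2CCCC1CCC2
F11 | step 6 | methyl (3S,9E)-11-(tert-butyldimethylsilyloxy)-3-[(tert-butyldimethylsilyloxy)methyl]-2-(dimethoxyphosphoryl)-4,8,8-trimethyl-5-oxoundec-9-enoate | CC(C)(C)[Si](C)(C)OC/C=C/C(C)(C)CCC(=O)C(C)[C@@H](CO[Si](C)(C)C(C)(C)C)C(C(=O)OC)P(=O)(OC)OC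
F12 | step 6 | methyl 2-(dimethoxyphosphoryl)-2-[(3S)-5-[(E)-6-hydroxy-3,3-dimethylhex-4-en-1-yl]-5-methoxy-4-methyloxolan-3-yl]acetate | OC/C=C/C(C)(C)CCC1(OC)OC[C@@H](C(C(=O)OC)P(=O)(OC)OC)C1C
F13 | step 6 | methyl 2-(dimethoxyphosphoryl)-2-[(3S)-5-[(E)-6-hydroxy-3,3-dimethylhex-4-en-1-yl]-4-methyl-2,3-dihydrofuran-3-yl]acetate | OC/C=C/C(C)(C)CCC1=C(C)[C@@H](CO1)C(C(=O)OC)P(=O)(OC)OC
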